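**Remark on the chemistry (assumption).** Ring A is numbered from the carbon that carries the ester carbonyl (C1; C2 OH, C3 CHO, C4 OMe, C5 H, C6 Me). Ring B is numbered from the carbon that carries the ester oxygen (C1'; C2' Me, C3' CO2H, C4' OH, C5' CHO, C6' OH). The triketide chain is numbered from the ester carbonyl (C1) to the methyl group (C8). LiN(SiMe3)2 and LiN(iPr)2 are used as purchased solutions.

## Structural features

The target is a depside: two benzene rings joined only by an aryl ester between the C1 carboxyl carbon of ring A and the oxygen on C1' of ring B, with no stereocentre anywhere. Ring A carries OH (C2), CHO (C3), OMe (C4) and Me (C6) and has one free position (C5); ring B is fully substituted. The ester is crowded on both sides: its acyl carbon sits between C2–OH and C6–Me, and its oxygen sits between C2'–Me and C6'–OH. Joining a finished ring A acid to a finished ring B phenol is therefore the hardest bond to make. Three features are fragile. The ester oxygen has a free hydroxyl on the neighbouring carbon C6' (a catechol monoester), so base can move or cleave the acyl group once that hydroxyl is free. There are two aryl aldehydes. Ring B is a β-resorcylic acid that can lose CO2. The real difficulty is the hindered ester combined with the regiochemistry of six different ring B substituents and the differentiation of three phenols from one methyl ether. The route exploits the fact that C1 (carboxyl), C2–O, C4–O and C6–Me of ring A form the orsellinate pattern, which is the aldol fold of a 3,5,7-trioxooctanoate. The ester can thus be made from an unhindered acylketene while C1 is still a chain carbon, and ring A is closed afterwards through the C1–C6 bond.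

## Logic of the disconnections

**18 ⇒ 17.** The O–C(CH3)3 bond of the ring B ester is cut. The free acid would be a β-resorcylic acid during formylation, so it stays masked until the end. A tert-butyl ester is chosen because it leaves under acid, which the aryl ester, aldehydes and phenols tolerate, and because it survives hydrogenolysis and amine bases. There is no skeletal gain; the forward step must cleave one ester and spare the other.

**17 ⇒ 16.** The C3–CHO and C5'–CHO bonds are cut together. Both carbons are ortho to phenols and are the only free ortho positions in 16. This removes two carbons and two sensitive aldehydes from every earlier step. The forward step must be strictly ortho-selective on both rings, must leave C5 of ring A alone, and must not move the acyl group to the neighbouring 6'-oxygen.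

**16 ⇒ 15 ⇒ 14.** The two O–CH2Ph bonds on ring B are cut, then the O–CH3 bond at C4. While ring B is benzylated, the only hydroxyl in 14 that is not hydrogen-bonded is C4–OH, so methylation needs no further protection. The gain is an unadorned orsellinate ring A in 14. The forward steps require a methylation that distinguishes C4–OH from the chelated C2–OH and a neutral debenzylation. All basic steps lie before the 6'-hydroxyl is freed.

**14 ⇒ 12.** The C1–C6 bond of ring A is cut (retro-aldol after formal rehydration). The aromatic ring and its two ortho substituents disappear, and the ester becomes that of an open β-keto acid. The forward step needs chain carbon 2 to attack the C7 ketone and not chain carbon 6 to attack the ester.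

**12 ⇒ 5 + 10 (through 11).** The acyl C1–O bond is cut. A ketene carbon is sp-hybridized and unhindered, needs no coupling agent, and 11 is released from 10 by heat alone. The gain is convergence into a C8 chain and ring B. The forward step requires that the di-ortho-substituted phenol capture 11 faster than 11 cyclizes onto its own enol.

**10 ⇒ 8 + 9, and 8 ⇒ 6 + 7.** Chain bonds C6–C7 and then C4–C5 are cut, each removing one acetyl unit from a terminal carbanion. This reduces the chain to three commercial building blocks. The forward steps require C-acylation and not O-acylation, and reaction at the terminal carbon of the dianion.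

**5 ⇒ 4 ⇒ 3 ⇒ 2 ⇒ 1.** The C1'–O bond is cut (through C1'–Br), then the O-benzyl bonds and the tert-butyl ester. Five of the six ring B substituents are already correctly placed in 1; only the oxygen between the methyl group and the 4-oxygen is missing. The forward sequence requires electrophilic substitution at that position and not at the one between the two oxygens, and conversion of a di-ortho-substituted aryl bromide into a phenol.

## Other disconnections considered

**Alternative 1:** Michael–Claisen annulation to a dihydro ring B.
- **Cut:** C2'–C3' and C5'–C6' of ring B, with ring A complete.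
- **Forward key step:** The enol ester methyl 2-(aroyloxy)but-2-enoate A1 (aroyl = 2-benzyloxy-3-(dimethoxymethyl)-4-methoxy-6-methylbenzoyl) would take up benzyl acetoacetate A2 at its β-carbon. The acetyl methyl carbon of the adduct would then close on the methyl ester to give the cyclohexane-1,3-dione A3. Dehydrogenation, C5' formylation, acetal hydrolysis and hydrogenolysis would follow.
- **In favour:** Ring A brings its formyl carbon and methoxy group from the start, so no late choice between C3 and C5 arises. On this point the alternative is better than the chosen plan. The depside C–O bond is made as an enol ester and not on a hindered phenol, which is equal to the chosen plan.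
- **Against:** A3 is one oxidation level below a resorcinol, so an oxidant must act in the presence of the electron-rich ring A and the acetal. The annulation needs alkoxide-grade base while A1 is an acyl donor. After ring closure the α-acyloxy ketone can pass the aroyl group between O1' and O6' through its enediol. A β-substituted acceptor with a donor at the α-carbon is a weak Michael acceptor.
- **Comparison:** Structurally both plans form the ester before the hindered ring exists. Mechanistically the chosen plan reaches the arene by dehydration alone under a weak amine base, whereas this one needs strong base and then an oxidant. In step count it should be longer by about two or three steps, since the protected ring A acid takes about six steps before the annulation.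

**Alternative 2:** Acyloxy-diene Diels–Alder reaction around the ester oxygen.
- **Cut:** C1'–C2' and C3'–C4'.
- **Forward key step:** The 4-aroyloxy-1-methoxy-1,3-bis(trimethylsilyloxy)buta-1,3-diene A4 would add to benzyl but-2-ynoate A5. Loss of the methoxy group from the adduct would aromatize ring B to the protected depside A6.
- **In favour:** Ring B appears aromatic and at the right oxidation level in one step. The regiochemistry follows from the polarization of the two partners. The ester oxygen would come from carboxylate alkylation, so hindered acylation is avoided just as in the chosen plan (equal). Only one formylation (C5') remains and ring A needs no late functionalization, which is better than the chosen plan.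
- **Against:** A 3-alkyl ynoate is a sluggish dienophile towards bis(silyloxy)dienes. The acyloxy group at the diene terminus lowers nucleophilicity and adds bulk. Making A4 requires deprotonation at the carbon bearing the aroyloxy group, with risk of acyl transfer. Lewis acids that could speed the cycloaddition threaten the silyl enol ethers and the acetal.
- **Comparison:** Step economy is about equal to the chosen plan. The chosen key step is unimolecular and driven by aromatization from inexpensive building blocks, while this one depends on an intermolecular cycloaddition between two deactivated partners. The alternative is stronger on late-stage regiocontrol and weaker on the reliability of its key step.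

**Alternative 3:** Danheiser benzannulation of ring A.
- **Cut:** C1–C2, C2–C3 and C4–C5 of ring A, with C5–C6 made in the ketene-forming step.
- **Forward key step:** Irradiation of the diazo ketone A7 would give a vinylketene by Wolff rearrangement. The siloxyalkyne A8 would add to it by [2+2] cycloaddition. Four-electron opening of the cyclobutenone, six-electron closure and tautomerization would give the ring B aryl benzoate A9.
- **In favour:** Like the chosen plan it builds ring A after the ester exists (equal). It places the formyl carbon at C3 through the regiochemistry of the ketene–ynol ether union, which is better than the chosen plan. It delivers C2–OH and C4–O already differentiated, though the silyl group must then be exchanged for methyl in two steps against one.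
- **Against:** A7 holds a diazo group and an electron-poor alkene in one molecule, so dipolar cycloaddition between molecules threatens it. Making A7 means acylating the hindered phenol 5 with one specific carboxyl of an unsymmetrical unsaturated diacid, and it needs a diazoalkane. A8 has an acetal next to the ynol ether. Four pericyclic events must succeed in sequence on an ester-substituted vinylketene.
- **Comparison:** The cascade is more convergent in bond count but more fragile than a single aldol closure. The route would be clearly longer, at roughly seventeen steps against twelve.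

Key step: step 8

## Route

**Step 1**
Reactants: 1 orsellinic acid (2,4-dihydroxy-6-methylbenzoic acid)
Product: 2 tert-butyl 2,4-dihydroxy-6-methylbenzoate
Conditions: O-tert-butyl-N,N'-diisopropylisourea (2.5 equiv), THF, rt
Reagents that add atoms: O-tert-butyl-N,N'-diisopropylisourea, CC(C)NC(=NC(C)C)OC(C)(C)C
Why: Isourea tert-butyl esterification: the carboxylic acid protonates the isourea and the carboxylate takes the tert-butyl group from the resulting cation, while the much less acidic phenols are left alone; room temperature avoids decarboxylation of the β-resorcylic acid.

**Step 2**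
Reactants: 2 tert-butyl 2,4-dihydroxy-6-methylbenzoate
Product: 3 tert-butyl 2,4-bis(benzyloxy)-6-methylbenzoate
Conditions: BnBr (2.4 equiv), K2CO3, DMF, 60 °C
Reagents that add atoms: benzyl bromide, BrCc1ccccc1
Why: Williamson ether synthesis on both phenoxides; the hydrogen-bonded 2-hydroxyl needs DMF and warming, and the hindered tert-butyl ester is inert to carbonate.

**Step 3**
Reactants: 3 tert-butyl 2,4-bis(benzyloxy)-6-methylbenzoate
Product: 4 tert-butyl 4,6-bis(benzyloxy)-3-bromo-2-methylbenzoate
Conditions: NBS (1.05 equiv), MeCN, 0 °C → rt, dark
Reagents that add atoms: N-bromosuccinimide, O=C1CCC(=O)N1Br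
Why: Electrophilic aromatic bromination; the position between the methyl group and one benzyloxy group is para to the other benzyloxy group and less crowded than the position between the two ethers, so bromine should enter there as in 3,5-dialkoxytoluenes, and ionic conditions in the dark spare the benzylic positions.

**Step 4**
Reactants: 4 tert-butyl 4,6-bis(benzyloxy)-3-bromo-2-methylbenzoate
Product: 5 tert-butyl 4,6-bis(benzyloxy)-3-hydroxy-2-methylbenzoate
Conditions: Pd2(dba)3 (cat.), 2-(di-tert-butylphosphino)-2',4',6'-triisopropylbiphenyl (cat.), KOH (3 equiv), 1,4-dioxane/H2O, 100 °C, degassed; then dilute HCl, 0 °C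
Reagents that add atoms: potassium hydroxide, [K+].[OH-]
Why: Palladium-catalysed hydroxylation of an aryl bromide: oxidative addition to zerovalent palladium, bromide–hydroxide exchange and C–O reductive elimination from the bulky biarylphosphine complex; the hindered tert-butyl ester and the benzyl ethers are inert to hydroxide, and exclusion of air protects the electron-rich phenoxide.

**Step 5**
Reactants: 6 2,2,6-trimethyl-4H-1,3-dioxin-4-one; 7 acetyl chloride
Product: 8 2,2-dimethyl-6-(2-oxopropyl)-4H-1,3-dioxin-4-one
Conditions: 6 (2 equiv), LiN(SiMe3)2 (2 equiv), THF, −78 °C; 7 (1 equiv), −78 → −20 °C; aq. NH4Cl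
Reagents that add atoms: none
Why: Vinylogous Claisen-type C-acylation: the lithium dienolate formed at the 6-methyl group is acylated at its terminal carbon by the acid chloride, and the second equivalent of dienolate takes up the acidic proton of the β-keto product.

**Step 6**
Reactants: 8 2,2-dimethyl-6-(2-oxopropyl)-4H-1,3-dioxin-4-one; 9 N-methoxy-N-methylacetamide
Product: 10 6-(2,4-dioxopentyl)-2,2-dimethyl-4H-1,3-dioxin-4-one
Conditions: LiN(iPr)2 (2.2 equiv), THF, −78 °C; 9 (1.1 equiv), −78 → −20 °C; 1 M HCl
Reagents that add atoms: none
Why: Dianion acylation with a Weinreb amide: the base removes first the doubly activated methylene proton and then a terminal methyl proton, the more reactive terminal carbanion adds to the amide, and the chelated tetrahedral intermediate prevents a second addition and proton transfer until the acidic work-up.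

**Step 7**
Reactants: 10 6-(2,4-dioxopentyl)-2,2-dimethyl-4H-1,3-dioxin-4-one; 5 tert-butyl 4,6-bis(benzyloxy)-3-hydroxy-2-methylbenzoate
Product: 12 tert-butyl 4,6-bis(benzyloxy)-2-methyl-3-[(3,5,7-trioxooctanoyl)oxy]benzoate, via acylketene 11 (not isolated)
Conditions: toluene, 110 °C, 10 (1.5 equiv) added in portions to 5 (0.3 M), argon; evaporate, use crude
Reagents that add atoms: none
Why: Thermal retro-hetero-Diels–Alder fragmentation of the dioxinone releases acetone and an acylketene, and the phenol O–H adds to the sp-hybridized ketene carbon, which is unhindered enough for a di-ortho-substituted phenol; a high phenol concentration and portionwise addition favour capture by the phenol over capture by the ketene's own C5 enol.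

**Step 8**
Reactants: 12 tert-butyl 4,6-bis(benzyloxy)-2-methyl-3-[(3,5,7-trioxooctanoyl)oxy]benzoate
Product: 14 tert-butyl 4,6-bis(benzyloxy)-3-[(2,4-dihydroxy-6-methylbenzoyl)oxy]-2-methylbenzoate, via aldol adduct 13 (not isolated)
Conditions: Et3N (3 equiv), 4 Å MS, CH2Cl2, 0 °C → rt; then AcOH (6 equiv), rt
Reagents that add atoms: none
Why: Triethylamine forms the enolate of chain carbon 2, the methylene between the aryl ester and the C3 ketone, and this carbon adds to the C7 methyl ketone to give the cyclic β-hydroxy ketone 13, creating the bond that becomes C1–C6 of ring A. Elimination of water across chain C6–C7 and enolization of the C3 and C5 carbonyls then give the resorcinol ring, and the gain in aromaticity makes the sequence irreversible. The closest known reaction type is the biomimetic aldol aromatization of 3,5,7-triketo esters released from diketo-dioxinones, which gives resorcylate esters. The single ring is closed in a 6-(enolendo)-exo-trig mode, with the enolate double bond C2=C3 inside the forming ring and the ketone oxygen outside it. The two sp3 centres of 13 are transient and are erased on aromatization, so no stereocontrol is needed. The step needs the aldol mode to prevail over Claisen closure of carbon 6 on the ester, over lactonization by the C5 enol oxygen and over loss of the aryloxide to a ketene. Three things should secure this: a ketone is a better acceptor than an ester under a weak amine base without a chelating metal, the C2' methyl and C6' benzyloxy groups flanking the ester oxygen shield the ester carbonyl, and the medium is dry and free of alcohols so that any aryloxide that leaves can only add back. Acetic acid at the end buffers the mixture and completes the dehydration.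

**Step 9**
Reactants: 14 tert-butyl 4,6-bis(benzyloxy)-3-[(2,4-dihydroxy-6-methylbenzoyl)oxy]-2-methylbenzoate
Product: 15 tert-butyl 4,6-bis(benzyloxy)-3-[(2-hydroxy-4-methoxy-6-methylbenzoyl)oxy]-2-methylbenzoate
Conditions: MeI (1.2 equiv), K2CO3 (1.5 equiv), acetone, rt
Reagents that add atoms: iodomethane, CI
Why: Williamson methylation; the C4 hydroxyl is para to the ester carbonyl and not hydrogen-bonded, so it is the more acidic and more nucleophilic phenol, while the C2 hydroxyl is held by its hydrogen bond to the ester carbonyl and ring B has no free hydroxyl at this stage.

**Step 10**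
Reactants: 15 tert-butyl 4,6-bis(benzyloxy)-3-[(2-hydroxy-4-methoxy-6-methylbenzoyl)oxy]-2-methylbenzoate
Product: 16 tert-butyl 4,6-dihydroxy-3-[(2-hydroxy-4-methoxy-6-methylbenzoyl)oxy]-2-methylbenzoate
Conditions: H2 (1 atm), 10% Pd/C, EtOAc, rt
Reagents that add atoms: none
Why: Catalytic hydrogenolysis of the two benzyl aryl ethers; the aryl ester and the tert-butyl ester are untouched, and the neutral medium gives the newly freed 6'-hydroxyl no chance to take over the acyl group.

**Step 11**
Reactants: 16 tert-butyl 4,6-dihydroxy-3-[(2-hydroxy-4-methoxy-6-methylbenzoyl)oxy]-2-methylbenzoate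
Product: 17 tert-butyl 5-formyl-3-[(3-formyl-2-hydroxy-4-methoxy-6-methylbenzoyl)oxy]-4,6-dihydroxy-2-methylbenzoate
Conditions: MgCl2 (6 equiv), Et3N (12 equiv), (CH2O)n (excess), THF, 65 °C; then 1 M HCl, 0 °C
Reagents that add atoms: paraformaldehyde (as formaldehyde), C=O
Why: Magnesium-mediated ortho-formylation (Casnati–Skattebøl reaction): each magnesium phenoxide delivers bound formaldehyde to its ortho carbon and the hydroxymethyl intermediate is oxidized by a second formaldehyde through hydride transfer; C3 of ring A and C5' of ring B are the only free ortho positions, so C5 of ring A, which is para to its phenol, should stay untouched, and the tert-butyl ester tolerates the conditions.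

**Step 12**
Reactants: 17 tert-butyl 5-formyl-3-[(3-formyl-2-hydroxy-4-methoxy-6-methylbenzoyl)oxy]-4,6-dihydroxy-2-methylbenzoate
Product: 18 5-formyl-3-[(3-formyl-2-hydroxy-4-methoxy-6-methylbenzoyl)oxy]-4,6-dihydroxy-2-methylbenzoic acid
Conditions: CF3CO2H/CH2Cl2 (1:3), 0 °C → rt
Reagents that add atoms: none
Why: Acidolysis of the tert-butyl ester by alkyl–oxygen cleavage with loss of 2-methylpropene; the hindered aryl ester, the chelated aldehydes and the phenols are stable to trifluoroacetic acid at room temperature, and the low temperature guards against decarboxylation.

## Compound list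

1 | orsellinic acid (2,4-dihydroxy-6-methylbenzoic acid) | Cc1cc(O)cc(O)c1C(=O)O | starting material
2 | tert-butyl 2,4-dihydroxy-6-methylbenzoate | Cc1cc(O)cc(O)c1C(=O)OC(C)(C)C | intermediate
3 | tert-butyl 2,4-bis(benzyloxy)-6-methylbenzoate | Cc1cc(OCc2ccccc2)cc(OCc2ccccc2)c1C(=O)OC(C)(C)C | intermediate
4 | tert-butyl 4,6-bis(benzyloxy)-3-bromo-2-methylbenzoate | Cc1c(Br)c(OCc2ccccc2)cc(OCc2ccccc2)c1C(=O)OC(C)(C)C | intermediate
5 | tert-butyl 4,6-bis(benzyloxy)-3-hydroxy-2-methylbenzoate (ring B phenol) | Cc1c(O)c(OCc2ccccc2)cc(OCc2ccccc2)c1C(=O)OC(C)(C)C | intermediate
6 | 2,2,6-trimethyl-4H-1,3-dioxin-4-one | CC1=CC(=O)OC(C)(C)O1 | starting material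
7 | acetyl chloride | CC(=O)Cl | starting material
8 | 2,2-dimethyl-6-(2-oxopropyl)-4H-1,3-dioxin-4-one | CC(=O)CC1=CC(=O)OC(C)(C)O1 | intermediate
9 | N-methoxy-N-methylacetamide | CON(C)C(C)=O | starting material
10 | 6-(2,4-dioxopentyl)-2,2-dimethyl-4H-1,3-dioxin-4-one | CC(=O)CC(=O)CC1=CC(=O)OC(C)(C)O1 | intermediate
11 | acylketene oct-1-ene-1,3,5,7-tetrone (formed and consumed in step 7) | CC(=O)CC(=O)CC(=O)C=C=O | intermediate
12 | tert-butyl 4,6-bis(benzyloxy)-2-methyl-3-[(3,5,7-trioxooctanoyl)oxy]benzoate | CC(=O)CC(=O)CC(=O)CC(=O)Oc1c(C)c(C(=O)OC(C)(C)C)c(OCc2ccccc2)cc1OCc1ccccc1 | intermediate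
13 | tert-butyl 4,6-bis(benzyloxy)-3-{[(2-hydroxy-2-methyl-4,6-dioxocyclohexyl)carbonyl]oxy}-2-methylbenzoate (aldol adduct, stereoisomer mixture, formed and consumed in step 8) | CC1(O)CC(=O)CC(=O)C1C(=O)Oc1c(C)c(C(=O)OC(C)(C)C)c(OCc2ccccc2)cc1OCc1ccccc1 | intermediate
14 | tert-butyl 4,6-bis(benzyloxy)-3-[(2,4-dihydroxy-6-methylbenzoyl)oxy]-2-methylbenzoate | Cc1cc(O)cc(O)c1C(=O)Oc1c(C)c(C(=O)OC(C)(C)C)c(OCc2ccccc2)cc1OCc1ccccc1 | intermediate
15 | tert-butyl 4,6-bis(benzyloxy)-3-[(2-hydroxy-4-methoxy-6-methylbenzoyl)oxy]-2-methylbenzoate | COc1cc(C)c(C(=O)Oc2c(C)c(C(=O)OC(C)(C)C)c(OCc3ccccc3)cc2OCc2ccccc2)c(O)c1 | intermediate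
16 | tert-butyl 4,6-dihydroxy-3-[(2-hydroxy-4-methoxy-6-methylbenzoyl)oxy]-2-methylbenzoate | COc1cc(C)c(C(=O)Oc2c(C)c(C(=O)OC(C)(C)C)c(O)cc2O)c(O)c1 | intermediate
17 | tert-butyl 5-formyl-3-[(3-formyl-2-hydroxy-4-methoxy-6-methylbenzoyl)oxy]-4,6-dihydroxy-2-methylbenzoate | COc1cc(C)c(C(=O)Oc2c(C)c(C(=O)OC(C)(C)C)c(O)c(C=O)c2O)c(O)c1C=O | intermediate
18 | 5-formyl-3-[(3-formyl-2-hydroxy-4-methoxy-6-methylbenzoyl)oxy]-4,6-dihydroxy-2-methylbenzoic acid | COc1cc(C)c(C(=O)Oc2c(C)c(C(=O)O)c(O)c(C=O)c2O)c(O)c1C=O | target

## Step count and least certain steps

Total: 12 steps. Longest linear sequence: 10 steps (steps 1–4 and 7–12 from orsellinic acid); the chain branch (steps 5 and 6) joins at step 7.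

**Step 8 (key step).** The ring B aryloxide may be lost from the ester before ring A has formed. This can happen by Claisen closure of carbon 6 on C1, by attack of the C5 enol oxygen on C1, or by elimination to a ketene that then cyclizes on its own enol. The cause is that an aryl ester is a far better acyl donor than the alkyl esters on which this folding is usually run. The fallback forms the ester bond conventionally and sets out from 5, with 1 as the source of ring A. Compound 1 is methylated at the carboxyl and the C4 hydroxyl (MeI, K2CO3, DMF) to methyl 2-hydroxy-4-methoxy-6-methylbenzoate F1, and this is saponified (KOH, aqueous DMSO, 90 °C) to 2-hydroxy-4-methoxy-6-methylbenzoic acid F2. F2 is condensed with 5 through its mixed anhydride with trifluoroacetic acid ((CF3CO)2O, toluene, 0 °C → rt), the usual way to esterify a hindered salicylic acid with a phenol. The route is rejoined at 15.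

**Step 7.** Capture of the acylketene by the di-ortho-substituted phenol may be too slow, so that the ketene is consumed by internal capture on its C5 enol or by dimerization. The fallback sets out from 10 and 5. Compound 10 is folded on its own with Et3N in CH2Cl2 to 7-hydroxy-2,2,5-trimethyl-4H-1,3-benzodioxin-4-one F3, which is methylated (MeI, K2CO3, acetone) to 7-methoxy-2,2,5-trimethyl-4H-1,3-benzodioxin-4-one F4. Irradiation of F4 at about 300 nm in CH2Cl2 with 5 expels acetone and gives a quinoketene that the phenol captures. This is a known photochemical acylation of hindered hydroxyl groups, and the route is rejoined at 15.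

**Step 11.** Two processes threaten this step. Formylation of the chelated, ester-deactivated ring A phenol may stop short. The magnesium phenoxide at O6' may take over or cleave the neighbouring acyl group under the basic conditions. The fallback replaces the base-mediated method by an acid-mediated one and sets out from 16. Rieche formylation (Cl2CHOMe, TiCl4, CH2Cl2, −20 → 0 °C, then aqueous HCl) is ortho-directed by the titanium phenoxides, and TiCl4 also removes the tert-butyl group. Compound 17 is bypassed and the route is rejoined at 18. No new compound is made.

**Step 3.** Bromination may occur at the position between the two benzyloxy groups or twice, because both free positions are activated by two ether oxygens. The fallback places the oxygen by a reaction with a fixed para preference and sets out from 2. Elbs persulfate oxidation (K2S2O8, aqueous KOH, 0 °C → rt) attacks para to the C2 phenoxide, the only open para position, and gives potassium 3-(tert-butoxycarbonyl)-4,6-dihydroxy-2-methylphenyl sulfate F5. Benzylation of both phenols (BnBr, K2CO3, DMF) gives potassium 4,6-bis(benzyloxy)-3-(tert-butoxycarbonyl)-2-methylphenyl sulfate F6. Brief hydrolysis of the sulfate (dilute HCl, THF, 40 °C) rejoins the route at 5.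

**Step 4.** Oxidative addition and C–O reductive elimination at a bromide flanked by a methyl and a benzyloxy group may be slow, so that reduction of the C–Br bond or air oxidation of the phenoxide takes over. The fallback makes the C–O bond through boron and sets out from 4. Miyaura borylation (bis(pinacolato)diboron, PdCl2(dppf), KOAc, 1,4-dioxane, 90 °C) gives tert-butyl 4,6-bis(benzyloxy)-2-methyl-3-(4,4,5,5-tetramethyl-1,3,2-dioxaborolan-2-yl)benzoate F7. Oxidation of the C–B bond (H2O2, aqueous NaHCO3, THF, 0 °C) rejoins the route at 5.

## Further compounds

F1 | step 8 | methyl 2-hydroxy-4-methoxy-6-methylbenzoate | COC(=O)c1c(C)cc(OC)cc1O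
F2 | step 8 | 2-hydroxy-4-methoxy-6-methylbenzoic acid | COc1cc(C)c(C(=O)O)c(O)c1
F3 | step 7 | 7-hydroxy-2,2,5-trimethyl-4H-1,3-benzodioxin-4-one | CC1(C)OC(=O)c2c(C)cc(O)cc2O1
F4 | step 7 | 7-methoxy-2,2,5-trimethyl-4H-1,3-benzodioxin-4-one | CC1(C)OC(=O)c2c(C)cc(OC)cc2O1
F0 | step 11 | none | none
F5 | step 3 | potassium 3-(tert-butoxycarbonyl)-4,6-dihydroxy-2-methylphenyl sulfate | Cc1c(OS(=O)(=O)[O-])c(O)cc(O)c1C(=O)OC(C)(C)C.[K+]
F6 | step 3 | potassium 4,6-bis(benzyloxy)-3-(tert-butoxycarbonyl)-2-methylphenyl sulfate | Cc1c(OS(=O)(=O)[O-])c(OCc2ccccc2)cc(OCc2ccccc2)c1C(=O)OC(C)(C)C.[K+]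
F7 | step 4 | tert-butyl 4,6-bis(benzyloxy)-2-methyl-3-(4,4,5,5-tetramethyl-1,3,2-dioxaborolan-2-yl)benzoate | Cc1c(B2OC(C)(C)C(C)(C)O2)c(OCc2ccccc2)cc(OCc2ccccc2)c1C(=O)OC(C)(C)C
A1 | alternative 1 | methyl 2-{[2-(benzyloxy)-3-(dimethoxymethyl)-4-methoxy-6-methylbenzoyl]oxy}but-2-enoate (alkene geometry not specified) | CC=C(OC(=O)c1c(C)cc(OC)c(C(OC)OC)c1OCc1ccccc1)C(=O)OC
A2 | alternative 1 | benzyl acetoacetate (benzyl 3-oxobutanoate) | CC(=O)CC(=O)OCc1ccccc1
A3 | alternative 1 | benzyl 5-{[2-(benzyloxy)-3-(dimethoxymethyl)-4-methoxy-6-methylbenzoyl]oxy}-6-methyl-2,4-dioxocyclohexane-1-carboxylate (diastereomer mixture) | CC1C(OC(=O)c2c(C)cc(OC)c(C(OC)OC)c2OCc2ccccc2)C(=O)CC(=O)C1C(=O)OCc1ccccc1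
A4 | alternative 2 | 4-{[2-(benzyloxy)-3-(dimethoxymethyl)-4-methoxy-6-methylbenzoyl]oxy}-1-methoxy-1,3-bis(trimethylsilyloxy)buta-1,3-diene (alkene geometries not specified) | COC(O[Si](C)(C)C)=CC(O[Si](C)(C)C)=COC(=O)c1c(C)cc(OC)c(C(OC)OC)c1OCc1ccccc1
A5 | alternative 2 | benzyl but-2-ynoate | CC#CC(=O)OCc1ccccc1
A6 | alternative 2 | benzyl 5-{[2-(benzyloxy)-3-(dimethoxymethyl)-4-methoxy-6-methylbenzoyl]oxy}-2,4-dihydroxy-6-methylbenzoate | O=C(OCc1ccccc1)c1c(C)c(OC(=O)c2c(C)cc(OC)c(C(OC)OC)c2OCc2ccccc2)c(O)cc1O
A7 | alternative 3 | 4,6-bis(benzyloxy)-3-(tert-butoxycarbonyl)-2-methylphenyl (2E)-5-diazo-3-methyl-4-oxopent-2-enoate | [N-]=[N+]=CC(=O)/C(C)=C/C(=O)Oc1c(C)c(C(=O)OC(C)(C)C)c(OCc2ccccc2)cc1OCc1ccccc1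
A8 | alternative 3 | 3,3-diethoxy-1-(triisopropylsilyloxy)prop-1-yne | CCOC(OCC)C#CO[Si](C(C)C)(C(C)C)C(C)C
A9 | alternative 3 | 4,6-bis(benzyloxy)-3-(tert-butoxycarbonyl)-2-methylphenyl 3-(diethoxymethyl)-2-hydroxy-6-methyl-4-(triisopropylsilyloxy)benzoate | CCOC(OCC)c1c(O)c(C(=O)Oc2c(C)c(C(=O)OC(C)(C)C)c(OCc3ccccc3)cc2OCc2ccccc2)c(C)cc1O[Si](C(C)C)(C(C)C)C(C)C
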